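**Plan**

1. Numbering (germacrane): ring A is the ten-membered carbocycle C1–C10 (C2 ketone, C8 methacrylate carbinol); ring B is the butenolide O–C6–C7=C11(C13H2OAc)–C12(=O).
2. Retrosynthetic cuts, in order: C7–C8 (ring A); O–C6 and C11–C12 of ring B (iodolactonisation and carbonylation of an allenoate); C6–C7 (alkynylation of a C6 enal); C2–C3 (propargylation of a C2 enal); C4–CH3/C5–C6 and C10–CH3/C1–C2 (carboalumination–formaldehyde).
3. Forward: the chain grows linearly from C8 to C6 by two carboalumination/formylation cycles joined by a propargylation; ring B is built on the C6 end; ring A is closed in step 14; desilylation, acetylation and oxidation to the C2 ketone finish the route.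
4. Enabling feature: C8 is an sp3 carbon that carries its acyloxy oxygen and is bonded directly to C7, the sp2 β-carbon of ring B. C8 can therefore enter as a configurationally free 1-acyloxyalkyl radical (C8 aldehyde plus methacryloyl chloride) and C7 as an alkenylnickel (from a C7–I bond).
5. Stereochemistry: both ring alkenes are E from syn carboalumination; C6 comes from a catalytic asymmetric alkynylation (4S carbinol), relayed centre→axis→centre (anti SN2′ carbonylation, anti iodolactonisation, net inversion) to 6R; C8 is set during ring closure by a chiral nickel catalyst in a stereoconvergent coupling.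

Key step: step 14

**Remarks**

- Assumption: the carbinol carbon C2 is oxidised to the ketone in the last step, so it is carried as both epimers; the SMILES of 8–12 and 15–24 leave it unassigned. In 21 the chlorine-bearing C8 is also unassigned, because both epimers are wanted.
- Abbreviations: TBS = tert-butyldimethylsilyl (TBSO = its ether), PMB = 4-methoxybenzyl (PMBO = its ether), DMP = Dess–Martin periodinane, DME = 1,2-dimethoxyethane.

**Route**

Step 1
Reactants: 1 but-3-yn-1-ol
Product: 2 1-[(but-3-yn-1-yloxy)methyl]-4-methoxybenzene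
Conditions: NaH, PMBCl, Bu4NI (cat.), THF/DMF, 0 °C → rt
Reagents that add atoms: 4-methoxybenzyl chloride, COc1ccc(CCl)cc1
Why: Williamson etherification protects the future C8 oxygen as an ether that is later removed oxidatively without touching silyl ethers.

Step 2
Reactants: 2 PMB ether of but-3-yn-1-ol
Product: 4 (2E)-5-(4-methoxybenzyloxy)-3-methylpent-2-en-1-ol, via alkenyldimethylalane 3 (not isolated)
Conditions: AlMe3, Cp2ZrCl2 (0.25 equiv), CH2Cl2, 0 °C → rt; then n-BuLi, THF, −78 → 0 °C; (CH2O)n, rt; aqueous work-up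
Reagents that add atoms: trimethylaluminium, C[Al](C)C; formaldehyde (as paraformaldehyde), C=O
Why: Negishi zirconium-catalysed carboalumination adds methyl and aluminium syn across the terminal alkyne, which fixes the E geometry of the future C1=C10 alkene, and the alkenylalanate is hydroxymethylated by formaldehyde.

Step 3
Reactants: 4 allylic alcohol
Product: 5 (2E)-5-(4-methoxybenzyloxy)-3-methylpent-2-enal
Conditions: MnO2, CH2Cl2, rt
Reagents that add atoms: none
Why: Manganese dioxide oxidation is selective for the allylic alcohol and keeps the alkene geometry.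

Step 4
Reactants: 5 enal; 6 3-bromoprop-1-yne (propargyl bromide)
Product: 8 (5E)-8-(4-methoxybenzyloxy)-6-methyloct-5-en-1-yn-4-ol (both C4 configurations), via allenylzinc bromide 7 (not isolated)
Conditions: Zn dust, THF, 0 °C → rt; aqueous NH4Cl
Reagents that add atoms: none
Why: Barbier-type zinc propargylation (SE2′ reaction of the allenylzinc) adds 1,2 to the enal and forms the C2–C3 bond; the new carbinol (future C2) is left uncontrolled on purpose.

Step 5
Reactants: 8 homopropargylic alcohol
Product: 9 tert-butyl{[(5E)-8-(4-methoxybenzyloxy)-6-methyloct-5-en-1-yn-4-yl]oxy}dimethylsilane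
Conditions: TBSCl, imidazole, DMF, rt
Reagents that add atoms: tert-butyldimethylsilyl chloride, CC(C)(C)[Si](C)(C)Cl
Why: Standard silylation masks the C2 oxygen until the final oxidation.

Step 6
Reactants: 9 silyl ether
Product: 11 (2E,6E)-5-(TBSO)-9-(PMBO)-3,7-dimethylnona-2,6-dien-1-ol, via alkenyldimethylalane 10 (not isolated)
Conditions: AlMe3, Cp2ZrCl2 (0.25 equiv), CH2Cl2, 0 °C → rt; then n-BuLi, THF, −78 → 0 °C; (CH2O)n, rt; aqueous work-up
Reagents that add atoms: trimethylaluminium, C[Al](C)C; formaldehyde (as paraformaldehyde), C=O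
Why: A second Negishi carboalumination–hydroxymethylation sets the E-configured C4=C5 alkene by syn addition and brings in C6.

Step 7
Reactants: 11 dienol
Product: 12 (2E,6E)-5-(TBSO)-9-(PMBO)-3,7-dimethylnona-2,6-dienal
Conditions: MnO2, CH2Cl2, rt
Reagents that add atoms: none
Why: Chemoselective allylic oxidation gives the C6 enal without isomerising the trisubstituted alkenes.

Step 8
Reactants: 12 dienal; 13 tert-butyldimethyl(prop-2-yn-1-yloxy)silane
Product: 15 (4S,5E,9E)-1,8-bis(TBSO)-12-(PMBO)-6,10-dimethyldodeca-5,9-dien-2-yn-4-ol, via alkynyl(methyl)zinc 14 (not isolated)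
Conditions: Me2Zn, (R,R)-ProPhenol (20 mol %), Ph3P=O (40 mol %), toluene, 0–4 °C
Reagents that add atoms: none
Why: Zinc–ProPhenol asymmetric alkynylation delivers the alkynylzinc to the Re face of the enal inside the chiral dinuclear zinc pocket and sets the 4S carbinol (future C6); the antipodal ligand is used if the facial sense proves opposite.

Step 9
Reactants: 15 propargylic alcohol
Product: 16 methyl carbonate of 15 (4S)
Conditions: ClCO2Me, pyridine, DMAP (cat.), CH2Cl2, 0 °C; used without chromatography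
Reagents that add atoms: methyl chloroformate, COC(=O)Cl
Why: Carbonate formation activates the propargylic C–O bond for ionisation by palladium without touching the stereocentre.

Step 10
Reactants: 16 propargylic carbonate
Product: 17 methyl (Ra,5E,9E)-2-[(TBSO)methyl]-8-(TBSO)-12-(PMBO)-6,10-dimethyldodeca-2,3,5,9-tetraenoate
Conditions: Pd2(dba)3 (2.5 mol %), PPh3 (20 mol %), CO (1–5 atm), THF/MeOH, 25–40 °C
Reagents that add atoms: carbon monoxide, [C-]#[O+]
Why: In this Tsuji-type alkoxycarbonylation, zerovalent palladium attacks the alkyne terminus C11 anti to the carbonate (SN2′), and the σ-allenylpalladium inserts CO and is captured by the carbonate-derived methoxide, so the 4S centre is translated into the allene axis and C12 is installed.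

Step 11
Reactants: 17 allenoate
Product: 18 (5R)-3-[(TBSO)methyl]-4-iodo-5-[(1E,5E)-4-(TBSO)-8-(PMBO)-2,6-dimethylocta-1,5-dien-1-yl]furan-2(5H)-one
Conditions: I2 (2 equiv), MeCN/H2O 15:1, rt, dark
Reagents that add atoms: iodine, II
Why: In this iodolactonisation of a 2,3-allenoate, iodine adds to the central allene carbon C7 while the ester carbonyl oxygen closes on C6 from the opposite face (anti addition) and iodide removes the methyl group, so the axis is translated into the 6R centre and ring B is formed with its C7–I handle.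

Step 12
Reactants: 18 iodobutenolide
Product: 19 (5R)-3-[(TBSO)methyl]-5-[(1E,5E)-4-(TBSO)-8-hydroxy-2,6-dimethylocta-1,5-dien-1-yl]-4-iodofuran-2(5H)-one
Conditions: DDQ, CH2Cl2/pH 7 buffer, 0 °C
Reagents that add atoms: none
Why: Oxidative PMB cleavage frees the C8 hydroxyl and leaves both silyl ethers, the vinyl iodide and the lactone untouched.

Step 13
Reactants: 19 primary alcohol
Product: 20 (3E,7E)-8-[(2R)-4-{[TBSO]methyl}-3-iodo-5-oxo-2,5-dihydrofuran-2-yl]-5-(TBSO)-3,7-dimethylocta-3,7-dienal
Conditions: DMP, NaHCO3, CH2Cl2, 0 °C → rt; used at once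
Reagents that add atoms: none
Why: Buffered Dess–Martin oxidation gives the β,γ-unsaturated C8 aldehyde under conditions mild enough to avoid conjugation of the alkene.

Step 14
Reactants: 20 iodo aldehyde
Product: 22 (6R,8S)-8-methacryloyloxy-2,13-bis(TBSO)germacra-1(10)E,4E,7(11)-trien-12,6-olide, via 1-chloroalkyl methacrylate 21 (not isolated)
Conditions: (a) methacryloyl chloride (1.05 equiv), ZnCl2 (5 mol %), CH2Cl2, −20 → 0 °C, volatiles removed; (b) NiBr2·DME (20 mol %), chiral indane-fused bis(oxazoline) ligand (24 mol %, antipode chosen for 8S), Mn powder, NaI (0.5 equiv), DMA/THF, slow addition to 2 mM, 0 °C → rt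
Reagents that add atoms: methacryloyl chloride, CC(=C)C(=O)Cl
Why: Proposed new method: the aldehyde and methacryloyl chloride first give the racemic 1-chloroalkyl ester (known ZnCl2-catalysed addition), then zerovalent nickel inserts into the C7–I bond of ring B, the alkenylnickel abstracts halogen from the tethered C8–Cl (C8–I after exchange with NaI) to give a planar 1-acyloxyalkyl radical, radical capture gives a trivalent alkenyl(alkyl)nickel, and reductive elimination forms C7–C8 while manganese returns nickel to the zerovalent state. The closest known reaction types are the nickel/bis(oxazoline)-catalysed enantioconvergent substitution of racemic 1-haloalkyl esters by organozinc reagents and the asymmetric reductive cross-electrophile coupling of alkenyl halides with secondary benzylic chlorides; the intramolecular medium-ring version is what is new. Ring A closes as a ten-membered carbocycle by C(sp2)–C(sp3) reductive elimination from an eleven-membered nickelacycle, with the C7=C11 double bond remaining exocyclic to ring A (exo mode at C7). C8 is the only new stereocentre: both C8 epimers of the chloride and both C2 epimers pass through the same radical, and the configuration is fixed at nickel by the chiral ligand (catalyst control, with the resident 6R centre as a possible matched or mismatched bias answered by the choice of ligand antipode), so the step is stereoconvergent and delivers the methacrylate already in place. The step needs site selectivity (oxidative addition only at the sp2 C–I bond, radical formation only at C8) and ring closure in preference to dimerisation, β-hydride loss or radical addition to the methacrylate; the different activation modes of the two halides, high dilution, the intramolecular abstraction–rebound sequence and the unfavourable 4-exo/5-endo geometry for attack on the methacrylate secure these, and the allylic silyl ether at C13 is inert to nickel.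

Step 15
Reactants: 22 bis-silyl macrocycle
Product: 23 (6R,8S)-2,13-dihydroxy-8-methacryloyloxygermacra-1(10)E,4E,7(11)-trien-12,6-olide
Conditions: HF·pyridine, pyridine/THF, 0 °C → rt
Reagents that add atoms: none
Why: Buffered fluoride desilylation removes both TBS groups without base, so neither ester migrates and C6 does not epimerise.

Step 16
Reactants: 23 diol
Product: 24 (6R,8S)-13-acetoxy-2-hydroxy-8-methacryloyloxygermacra-1(10)E,4E,7(11)-trien-12,6-olide
Conditions: AcCl (1.1 equiv), 2,4,6-collidine, CH2Cl2, −78 °C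
Reagents that add atoms: acetyl chloride, CC(=O)Cl
Why: Acetyl chloride with collidine at low temperature acylates the primary C13 hydroxyl selectively over the secondary C2 hydroxyl.

Step 17
Reactants: 24 allylic alcohol
Product: 25 (6R,8S)-13-acetoxy-8-methacryloyloxy-2-oxogermacra-1(10)E,4E,7(11)-trien-12,6-olide (CNP0325594.1)
Conditions: DMP, NaHCO3, CH2Cl2, 0 °C
Reagents that add atoms: none
Why: Buffered Dess–Martin oxidation converts both C2 epimers into the single enone under neutral conditions that should not move the C4=C5 alkene into conjugation or disturb C6 and C8.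

**Compound list**

1 | but-3-yn-1-ol | C#CCCO | starting material
2 | 1-[(but-3-yn-1-yloxy)methyl]-4-methoxybenzene | C#CCCOCc1ccc(OC)cc1 | intermediate
3 | [(1E)-4-(4-methoxybenzyloxy)-2-methylbut-1-en-1-yl]dimethylalane | C[Al](C)/C=C(\C)CCOCc1ccc(OC)cc1 | intermediate
4 | (2E)-5-(4-methoxybenzyloxy)-3-methylpent-2-en-1-ol | OC/C=C(\C)CCOCc1ccc(OC)cc1 | intermediate
5 | (2E)-5-(4-methoxybenzyloxy)-3-methylpent-2-enal | O=C/C=C(\C)CCOCc1ccc(OC)cc1 | intermediate
6 | 3-bromoprop-1-yne (propargyl bromide) | C#CCBr | starting material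
7 | bromo(propa-1,2-dien-1-yl)zinc | C=C=C[Zn]Br | intermediate
8 | (5E)-8-(4-methoxybenzyloxy)-6-methyloct-5-en-1-yn-4-ol, both C4 configurations | C#CCC(O)/C=C(\C)CCOCc1ccc(OC)cc1 | intermediate
9 | tert-butyl{[(5E)-8-(4-methoxybenzyloxy)-6-methyloct-5-en-1-yn-4-yl]oxy}dimethylsilane | C#CCC(O[Si](C)(C)C(C)(C)C)/C=C(\C)CCOCc1ccc(OC)cc1 | intermediate
10 | [(1E,5E)-4-(TBSO)-8-(PMBO)-2,6-dimethylocta-1,5-dien-1-yl]dimethylalane | C[Al](C)/C=C(\C)CC(O[Si](C)(C)C(C)(C)C)/C=C(\C)CCOCc1ccc(OC)cc1 | intermediate
11 | (2E,6E)-5-(TBSO)-9-(PMBO)-3,7-dimethylnona-2,6-dien-1-ol | OC/C=C(\C)CC(O[Si](C)(C)C(C)(C)C)/C=C(\C)CCOCc1ccc(OC)cc1 | intermediate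
12 | (2E,6E)-5-(TBSO)-9-(PMBO)-3,7-dimethylnona-2,6-dienal | O=C/C=C(\C)CC(O[Si](C)(C)C(C)(C)C)/C=C(\C)CCOCc1ccc(OC)cc1 | intermediate
13 | tert-butyldimethyl(prop-2-yn-1-yloxy)silane | C#CCO[Si](C)(C)C(C)(C)C | starting material
14 | {3-[(TBS)oxy]prop-1-yn-1-yl}(methyl)zinc | C[Zn]C#CCO[Si](C)(C)C(C)(C)C | intermediate
15 | (4S,5E,9E)-1,8-bis(TBSO)-12-(PMBO)-6,10-dimethyldodeca-5,9-dien-2-yn-4-ol | CC(C)(C)[Si](C)(C)OCC#C[C@@H](O)/C=C(\C)CC(O[Si](C)(C)C(C)(C)C)/C=C(\C)CCOCc1ccc(OC)cc1 | intermediate
16 | methyl carbonate of 15 (4S) | CC(C)(C)[Si](C)(C)OCC#C[C@@H](OC(=O)OC)/C=C(\C)CC(O[Si](C)(C)C(C)(C)C)/C=C(\C)CCOCc1ccc(OC)cc1 | intermediate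
17 | methyl (Ra,5E,9E)-2-[(TBSO)methyl]-8-(TBSO)-12-(PMBO)-6,10-dimethyldodeca-2,3,5,9-tetraenoate | COC(=O)C(CO[Si](C)(C)C(C)(C)C)=[C@]=C([H])/C=C(\C)CC(O[Si](C)(C)C(C)(C)C)/C=C(\C)CCOCc1ccc(OC)cc1 | intermediate
18 | (5R)-3-[(TBSO)methyl]-4-iodo-5-[(1E,5E)-4-(TBSO)-8-(PMBO)-2,6-dimethylocta-1,5-dien-1-yl]furan-2(5H)-one | CC(C)(C)[Si](C)(C)OCC1=C(I)[C@@H](/C=C(\C)CC(O[Si](C)(C)C(C)(C)C)/C=C(\C)CCOCc2ccc(OC)cc2)OC1=O | intermediate
19 | (5R)-3-[(TBSO)methyl]-5-[(1E,5E)-4-(TBSO)-8-hydroxy-2,6-dimethylocta-1,5-dien-1-yl]-4-iodofuran-2(5H)-one | CC(C)(C)[Si](C)(C)OCC1=C(I)[C@@H](/C=C(\C)CC(O[Si](C)(C)C(C)(C)C)/C=C(\C)CCO)OC1=O | intermediate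
20 | (3E,7E)-8-[(2R)-4-{[TBSO]methyl}-3-iodo-5-oxo-2,5-dihydrofuran-2-yl]-5-(TBSO)-3,7-dimethylocta-3,7-dienal | CC(C)(C)[Si](C)(C)OCC1=C(I)[C@@H](/C=C(\C)CC(O[Si](C)(C)C(C)(C)C)/C=C(\C)CC=O)OC1=O | intermediate
21 | 1-chloroalkyl methacrylate of 20 (1-chloro at the former aldehyde carbon, both configurations) | CC(C)(C)[Si](C)(C)OCC1=C(I)[C@@H](/C=C(\C)CC(O[Si](C)(C)C(C)(C)C)/C=C(\C)CC(Cl)OC(=O)C(C)=C)OC1=O | intermediate
22 | (6R,8S)-8-methacryloyloxy-2,13-bis(TBSO)germacra-1(10)E,4E,7(11)-trien-12,6-olide | C=C(C)C(=O)O[C@H]1C/C(C)=C/C(O[Si](C)(C)C(C)(C)C)C/C(C)=C/[C@H]2OC(=O)C(CO[Si](C)(C)C(C)(C)C)=C12 | intermediate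
23 | (6R,8S)-2,13-dihydroxy-8-methacryloyloxygermacra-1(10)E,4E,7(11)-trien-12,6-olide | C=C(C)C(=O)O[C@H]1C/C(C)=C/C(O)C/C(C)=C/[C@H]2OC(=O)C(CO)=C12 | intermediate
24 | (6R,8S)-13-acetoxy-2-hydroxy-8-methacryloyloxygermacra-1(10)E,4E,7(11)-trien-12,6-olide | C=C(C)C(=O)O[C@H]1C/C(C)=C/C(O)C/C(C)=C/[C@H]2OC(=O)C(COC(C)=O)=C12 | intermediate
25 | (6R,8S)-13-acetoxy-8-methacryloyloxy-2-oxogermacra-1(10)E,4E,7(11)-trien-12,6-olide (CNP0325594.1) | C=C(C)C(=O)O[C@H]1C/C(C)=C/C(=O)C/C(C)=C/[C@H]2OC(=O)C(COC(C)=O)=C12 | target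

**Step count and risks**

Total steps: 17. Longest linear sequence: 17 (from but-3-yn-1-ol; 6 and 13 are bought).

The three steps most likely to fail:

1. Step 14 (Proposed new method). The ring closure may lose to intermolecular coupling, to reduction of the C7–I bond, or to β-hydride loss at C8 giving a dienyl ester; the catalyst may also fail to override the facial bias of the 6R centre. Fallback with known chemistry, setting out from 20: a Nozaki–Hiyama–Kishi macrocyclisation (CrCl2, catalytic NiCl2, DMSO/THF, high dilution, optionally with a chiral sulfonamide ligand on chromium) should insert divalent chromium/nickel into the C7–I bond and add the alkenylchromium to the C8 aldehyde, giving (6R,8S)-8-hydroxy-2,13-bis(TBSO)germacra-1(10)E,4E,7(11)-trien-12,6-olide F1. Acylation with methacrylic anhydride/DMAP comes back to the route at 22. If the 8R epimer prevails, Mitsunobu esterification with methacrylic acid inverts C8 and also reaches 22.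

2. Step 10. Ionisation may run through the neighbouring alkene (π-allyl) instead of the alkyne, which would cause carbonylation at C6 or erosion of the centre-to-axis transfer, and the vinylallene product may react further with palladium. Fallback, setting out from 12:
   - alkynylation with the antipodal ProPhenol ligand gives the (4R)-carbinol (4R,5E,9E)-1,8-bis(TBSO)-12-(PMBO)-6,10-dimethyldodeca-5,9-dien-2-yn-4-ol F2;
   - KH/ICH2SnBu3 gives its tributylstannylmethyl ether F3;
   - n-BuLi at −78 °C triggers a Still–Wittig [2,3]-rearrangement (suprafacial, syn SN2′ onto the alkyne), which gives the allenylmethanol F4 with the same allene axis as 17;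
   - MnO2 gives the allenal F5 and Pinnick oxidation the allenoic acid F6;
   - iodolactonisation (I2, NaHCO3, MeCN) comes back to the route at 18.

3. Step 8. Facial discrimination may be poor, or addition slow, on the β,β-disubstituted enal, which would erode the C6 configuration that everything downstream relays. Fallback, setting out from 12: addition of the lithium acetylide of 13 (n-BuLi, THF, −78 °C) gives the carbinol as both C4 epimers, 1,8-bis(TBSO)-12-(PMBO)-6,10-dimethyldodeca-5,9-dien-2-yn-4-ol F7. MnO2 gives the alkynyl ketone F8, and reagent-controlled reduction with (S)-Alpine-borane (alkyne as the small group) comes back to the route at 15.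

**Further compounds**

F1 | step 14 | (6R,8S)-8-hydroxy-2,13-bis(TBSO)germacra-1(10)E,4E,7(11)-trien-12,6-olide | O[C@H]1C/C(C)=C/C(O[Si](C)(C)C(C)(C)C)C/C(C)=C/[C@H]2OC(=O)C(CO[Si](C)(C)C(C)(C)C)=C12
F2 | step 10 | (4R,5E,9E)-1,8-bis(TBSO)-12-(PMBO)-6,10-dimethyldodeca-5,9-dien-2-yn-4-ol | CC(C)(C)[Si](C)(C)OCC#C[C@H](O)/C=C(\C)CC(O[Si](C)(C)C(C)(C)C)/C=C(\C)CCOCc1ccc(OC)cc1
F3 | step 10 | tributylstannylmethyl ether of F2 (4R) | CCCC[Sn](CCCC)(CCCC)CO[C@@H](C#CCO[Si](C)(C)C(C)(C)C)/C=C(\C)CC(O[Si](C)(C)C(C)(C)C)/C=C(\C)CCOCc1ccc(OC)cc1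
F4 | step 10 | (5E,9E)-2-[(TBSO)methyl]-8-(TBSO)-12-(PMBO)-6,10-dimethyldodeca-2,3,5,9-tetraen-1-ol, allene axis as in 17 | OCC(CO[Si](C)(C)C(C)(C)C)=[C@]=C([H])/C=C(\C)CC(O[Si](C)(C)C(C)(C)C)/C=C(\C)CCOCc1ccc(OC)cc1
F5 | step 10 | (5E,9E)-2-[(TBSO)methyl]-8-(TBSO)-12-(PMBO)-6,10-dimethyldodeca-2,3,5,9-tetraenal, allene axis as in 17 | O=CC(CO[Si](C)(C)C(C)(C)C)=[C@]=C([H])/C=C(\C)CC(O[Si](C)(C)C(C)(C)C)/C=C(\C)CCOCc1ccc(OC)cc1
F6 | step 10 | (5E,9E)-2-[(TBSO)methyl]-8-(TBSO)-12-(PMBO)-6,10-dimethyldodeca-2,3,5,9-tetraenoic acid, allene axis as in 17 | OC(=O)C(CO[Si](C)(C)C(C)(C)C)=[C@]=C([H])/C=C(\C)CC(O[Si](C)(C)C(C)(C)C)/C=C(\C)CCOCc1ccc(OC)cc1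
F7 | step 8 | (5E,9E)-1,8-bis(TBSO)-12-(PMBO)-6,10-dimethyldodeca-5,9-dien-2-yn-4-ol, both C4 configurations | CC(C)(C)[Si](C)(C)OCC#CC(O)/C=C(\C)CC(O[Si](C)(C)C(C)(C)C)/C=C(\C)CCOCc1ccc(OC)cc1
F8 | step 8 | (5E,9E)-1,8-bis(TBSO)-12-(PMBO)-6,10-dimethyldodeca-5,9-dien-2-yn-4-one | CC(C)(C)[Si](C)(C)OCC#CC(=O)/C=C(\C)CC(O[Si](C)(C)C(C)(C)C)/C=C(\C)CCOCc1ccc(OC)cc1
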